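## Structural features

Lespecyrtin E4 is a pterocarpan in which benzene rings A and D are joined through chromane ring B (O5, C6, C6a, C11a, C11b, C4a) and dihydrobenzofuran ring C (C6a, C6b, C10a, O11, C11a), the two sharing the C6a–C11a bond. Each benzene ring also carries a fused 2,2-dimethyl-2H-pyran, linear on ring A (C2/C3, oxygen on C3) and on C7/C8 of ring D (oxygen on C8). The only stereocenters are the adjacent C6a and C11a, both R with cis hydrogens, and because a trans B/C fusion is too strained, fixing C11a in a ring-forming event also fixes C6a. Ring D is hexasubstituted (C6b, C7 vinyl, C8–O, C9–OH, C10 prenyl, C10a–O) with its three oxygens in a 1,2,4 pattern, and this crowding together with the enantioselective creation of C11a is the real difficulty. The fragile groups are the two chromene double bonds, the prenyl group next to the free C9 phenol (acid closes it to a chromane) and the C11a–O11 bond, a benzylic ether activated by the ortho and para oxygens of ring A that ionises under acid. The key step uses the fact that C11a–C6a–C6 is, at the enal oxidation level, the C2=C3–CHO unit of a ring D benzofuran-3-carbaldehyde, while ring A is a phenol that is nucleophilic at C11b (ortho to O5, para to the pyran oxygen on C3) and carries O5 next to it. The oxygen pattern of ring D helps as well, since O8 and O9 each have a single free ortho carbon (C7 and C10), so sigmatropic shifts from these oxygens can only end there.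

## Logic of the disconnections

26 to 25: the O9–Si bond is cut. The C9 phenol has to be masked through oxidation, amine catalysis and the Mitsunobu step, and a silyl ether is chosen over an acetal because it comes off with fluoride. Acid at this stage would threaten the prenyl group, both chromenes and C11a–O11. The forward step must be strictly non-acidic.

25 to 24 to 23: the O5–C6 ether bond is cut and C6 is traced back to the lactol oxidation level. This replaces a direct acidic deoxygenation, which could also ionise C11a–O11, by hydride reduction and a Mitsunobu etherification. The demand is that C6a keeps its configuration while 23 reacts through its ring-open tautomer 22.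

23 to 5 and 21: C11a–C11b and O5–C6 are cut. This splits the molecule into two achiral fragments of similar size, each carrying one pyran, and leaves both stereocenters to one catalytic event. The forward step must add the phenol carbon of 5 to C11a of 21 with dearomatisation of the furan ring, on one face only, and then let O5 close ring B as the cis lactol.

21 to 20 to 19: only the oxidation level of C6 changes (aldehyde, alcohol, ester). The ester is the robust form in which ring D is decorated. The demand is chemoselective reduction and a mild oxidation of the heteroaryl carbinol.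

19 to 17 and 18, and 17 to 15 and 16: the prenyl double bond is cut by a metathesis transform to an allyl group, and the O9–Si bond is cut back to the phenol. An allyl group can be placed on C10 by a plain Claisen shift and survives acid, which a prenyl group would not. The forward metathesis must leave the chromene double bond alone.

15 to 13 (through 14): the C10–allyl bond and the C7–vinyl bond of the pyran are traced back to the O9 allyl ether and the O8 1,1-dimethylpropargyl ether. Two C–C bonds and one ring then come from one thermal operation, with regiochemistry forced by the oxygen pattern. The demand is that both rearrangements run cleanly at one temperature.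

13 to 11 and 12: the O8–C bond of the tertiary propargyl ether is cut. This leaves a single free phenol to alkylate.

11 to 8 and 9 (through 10): the furan ring is cut at C6a–C6b and O11–C11a. This is the only strongly acidic operation of the route, so it is placed before any prenyl, chromene or silyl group exists. The reverse order would expose an ortho-prenyl phenol and a chromene to HBF4 and H2SO4.

8 to 6 and 7: the O9–allyl bond is cut. The three hydroxyls of 6 differ enough in acidity for the one para to the formyl group to be alkylated alone. The demand is mono-alkylation under exclusion of air.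

5 to 3 (through 4) to 1 and 2: the chromene double bond is traced to the benzylic alcohol and then the ketone, and the chromanone is cut at the aryl–acyl bond and the O–CMe2 bond. This route gives only the 7-hydroxy (linear-type) chromene, which an aryl propargyl ether rearrangement of a resorcinol ether would not guarantee.

## Other disconnections considered

Alternative 1: The cut goes through ring D itself. C6b–C10a, C9–C10 and C8–C9 are disconnected, so that rings C and D both arise from a diazo enone on C6a and an alkynyl ether on the C11a oxygen of a preformed cis-3,4-disubstituted chromane, the diazo ketone A1.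
- Forward step: irradiation of A1 triggers a Wolff rearrangement. The resulting ketene adds to the tethered ynol ether in a [2+2] sense, the four-membered ring opens (4π), and 6π closure with tautomerisation gives the phenol A2. A2 is a 9-hydroxy-10-prenyl pterocarpan whose O8 already carries the 1,1-dimethylpropargyl group for a last Claisen/oxa-6π step to 26.
- In its favour: the hexasubstituted ring D is assembled with every substituent placed by connectivity instead of by successive aromatic substitutions. C9–OH emerges free, so no protecting group is needed. Three C–C bonds and two rings form in one operation. On these three points it is better than the chosen plan, whose key step forms one C–C bond, one C–O bond and one ring. Ketene–alkyne benzannulation with heteroatom-substituted alkynes also has more precedent than a dearomative iminium addition to a benzofuran, which is a further point for the alternative.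
- Against it here: the key step creates no stereocenter, so C6a and C11a must be set, cis, during the synthesis of A1; the chosen plan does this catalytically in its key step. A secondary alkynyl ether on the doubly activated benzylic C11a is prone to ionisation and to retro-ene loss of ketene. The diazo ketone sits next to the epimerisable C6a. The ring A chromene is itself photoactive (reversible electrocyclic opening) under the irradiation.
- Comparison: the ring D pyran still needs a thermal step after the benzannulation, so the end games are equal in length. The route to A1 (chromane with two stereocenters, ynol ether, diazo transfer) is judged longer and less convergent than the union of 5 and 21.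

Alternative 2: The cut is C6a–C11a. Ring C is closed by insertion of a metal carbenoid, generated from the ring D aryldiazoacetate A3, into the benzylic C–H bond of its ortho O–CH2–aryl ether, giving the cis-2-aryl-2,3-dihydrobenzofuran-3-carboxylate A4.
- Forward step: a chiral dirhodium tetracarboxylate of the Rh2(S-PTTL)4 type decomposes A3 and the 1,5-insertion sets C6a and C11a together. Ester reduction, desilylation and Mitsunobu closure of ring B, then propargylation of O8, Claisen/oxa-6π closure of the ring D pyran and removal of the O9 acetal would lead from A4 to 26.
- In its favour: this is an established reaction class with high cis and enantioselectivity for this ring type, so it is better than the chosen plan on precedent and on mechanistic risk. It sets both stereocenters under catalyst control, which is equal to the chosen plan. Ring B closes by the same Mitsunobu etherification, equal again.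
- Against it here: the carbenoid can also cyclopropanate the prenyl and chromene double bonds. A4 is the less stable epimer and must be reduced before any basic step. Ring D is not complete in A4 (C7–H, silyl ether on O8), so five or six operations follow the key step against three in the chosen plan. The O9 acetal has to be cleaved by acid at the very end, next to the prenyl group, two chromenes and the C11a–O11 bond. A3 needs a linear build-up (arylacetate homologation on ring D, O-benzylation to join ring A, diazo transfer) that is less convergent than joining 5 and 21.
- Comparison: the two plans are judged comparable in length before the key step, and the chosen plan is shorter after it.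

Alternative 3: Both pyran rings are cut at once, at the C2–vinyl and C7–vinyl bonds and the two O–CMe2 bonds. This leads back to the 3,8-dihydroxy-9-methoxy-10-prenyl pterocarpan-2,7-dicarbaldehyde A5 and the vinyl Grignard reagent A6.
- Forward step: excess A6 adds to both formyl groups of the bis-phenoxide of A5. Twofold loss of water to the ortho-quinone methide (1-oxatriene) level and twofold oxa-6π electrocyclisation then close both chromenes in the same flask. The product is A7, the 9-O-methyl ether of 26.
- In its favour: four bonds and two rings form in one flask, which is better than the chosen key step on bonds and rings formed. Both acid-sensitive chromenes are introduced at the very end. The pterocarpan core could come from established isoflavonoid chemistry. C7 is the only free site of ring D for formylation.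
- Against it here: the methyl ether on O9 of A7 must be removed last, and the Lewis acids or hot thiolates that cleave aryl methyl ethers would not spare the chromenes, the prenyl group next to the liberated phenol or the C11a–O11 bond. This is the decisive weakness. Formylation of ring A must select C2 over C4. The C10 prenyl group cannot come from a Claisen shift once O9 is methylated. The key step sets no stereocenter, whereas the chosen key step sets both.
- Comparison: the step itself is short, but A5 is a complete, doubly formylated pterocarpan, so the overall count is not judged lower.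

Key step: step 11

Remark: ring D intermediates are named as benzofurans, and "4,5-(2,2-dimethylpyrano)" means a 2,2-dimethyl-2H-pyran fused at C4/C5 with its oxygen on C5; the lactol of the key step has a third, anomeric center at C6 (one anomer drawn, removed in step 12), its C6a descriptor is S only through changed priorities, and O9 is carried as a tert-butyldimethylsilyl ether.

## Route

Step 1
Reactants: 1 resorcinol; 2 3-methylbut-2-enoic acid
Product: 3 7-hydroxy-2,2-dimethylchroman-4-one
Conditions: MeSO3H, P2O5, 70 °C
Reagents that add atoms: 3-methylbut-2-enoic acid (2), CC(C)=CC(=O)O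
Why: Friedel–Crafts acylation of resorcinol para to one hydroxyl, followed by intramolecular oxa-Michael addition of the ortho hydroxyl to the enone, is the standard entry to this chromanone and gives only the 7-hydroxy isomer.

Step 2
Reactants: 3 7-hydroxy-2,2-dimethylchroman-4-one
Product: 5 7-hydroxy-2,2-dimethyl-2H-chromene, via 2,2-dimethylchromane-4,7-diol 4 (not isolated)
Conditions: LiAlH4, THF, 0 °C to rt; then 2 M HCl, THF, rt
Reagents that add atoms: none
Why: Hydride reduction of the aryl ketone gives a para-hydroxybenzylic alcohol that loses water through a para-quinone methide under mild acid to the conjugated chromene (reduction–dehydration); short contact with dilute acid limits dimerisation of the chromene.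

Step 3
Reactants: 6 2,4,5-trihydroxybenzaldehyde; 7 allyl bromide
Product: 8 4-(allyloxy)-2,5-dihydroxybenzaldehyde
Conditions: NaHCO3 (1.1 equiv), DMF, 40 °C, argon
Reagents that add atoms: allyl bromide (7), C=CCBr
Why: Williamson etherification; the 4-OH is para to the formyl group and the most acidic, the 2-OH is held in a hydrogen bond to the carbonyl and the 5-OH is only meta, so one equivalent of weak base ionises and alkylates O4; air is excluded because the 2,5-dihydroxy unit is a hydroquinone.

Step 4
Reactants: 8 4-(allyloxy)-2,5-dihydroxybenzaldehyde; 9 ethyl diazoacetate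
Product: 11 ethyl 6-(allyloxy)-5-hydroxybenzofuran-3-carboxylate, via hemiacetal 2-hydroxy-2,3-dihydrobenzofuran 10 (not isolated)
Conditions: HBF4·OEt2 (10 mol %), CH2Cl2, rt; then conc. H2SO4 (cat.), rt
Reagents that add atoms: ethyl diazoacetate (9), CCOC(=O)C=[N+]=[N-]
Why: Acid-catalysed addition of the diazoacetate to the aldehyde, 1,2-shift of the electron-rich aryl group with loss of N2 (Roskamp-type homologation) and closure give hemiacetal 10, which is dehydrated to the benzofuran-3-carboxylate; this established salicylaldehyde-to-benzofuran method is run here, before any prenyl, chromene or silyl group is present.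

Step 5
Reactants: 11 ethyl 6-(allyloxy)-5-hydroxybenzofuran-3-carboxylate; 12 3-chloro-3-methylbut-1-yne
Product: 13 ethyl 6-(allyloxy)-5-[(2-methylbut-3-yn-2-yl)oxy]benzofuran-3-carboxylate
Conditions: K2CO3, KI, CuI (cat.), acetone, 60 °C
Reagents that add atoms: 3-chloro-3-methylbut-1-yne (12), CC(C)(Cl)C#C
Why: Copper-assisted O-alkylation of a phenol with the tertiary propargylic chloride is the usual way to 1,1-dimethylpropargyl aryl ethers, and only one phenol is left to react.

Step 6
Reactants: 13 ethyl 6-(allyloxy)-5-[(2-methylbut-3-yn-2-yl)oxy]benzofuran-3-carboxylate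
Product: 15 ethyl 7-allyl-6-hydroxy-4,5-(2,2-dimethylpyrano)benzofuran-3-carboxylate, via chromene allyl ether 14 (not isolated)
Conditions: PhNEt2, 190 °C, sealed tube, argon
Reagents that add atoms: none
Why: Aromatic propargyl Claisen shift from O8 to C7 (its only free ortho carbon), enolisation, 1,5-hydrogen shift and oxa-6π closure give chromene 14, and at the same temperature the aromatic Claisen shift of the allyl group from O9 to C10 (again the only free ortho carbon) gives 15; the 1,2,4-oxygen pattern enforces both regiochemistries.

Step 7
Reactants: 15 ethyl 7-allyl-6-hydroxy-4,5-(2,2-dimethylpyrano)benzofuran-3-carboxylate; 16 tert-butyldimethylsilyl chloride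
Product: 17 ethyl 7-allyl-6-[(tert-butyldimethylsilyl)oxy]-4,5-(2,2-dimethylpyrano)benzofuran-3-carboxylate
Conditions: imidazole, DMF, 40 °C
Reagents that add atoms: tert-butyldimethylsilyl chloride (16), CC(C)(C)[Si](C)(C)Cl
Why: Silylation of the hindered phenol; the silyl ether tolerates hydride, MnO2, amine catalysis and Mitsunobu conditions and is removed at the end by fluoride without acid.

Step 8
Reactants: 17 ethyl 7-allyl-6-[(tert-butyldimethylsilyl)oxy]-4,5-(2,2-dimethylpyrano)benzofuran-3-carboxylate; 18 2-methylbut-2-ene
Product: 19 ethyl 6-[(tert-butyldimethylsilyl)oxy]-7-(3-methylbut-2-enyl)-4,5-(2,2-dimethylpyrano)benzofuran-3-carboxylate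
Conditions: second-generation Grubbs catalyst RuCl2(=CHPh)(H2IMes)(PCy3) (5 mol %), 2-methylbut-2-ene/CH2Cl2, 40 °C
Reagents that add atoms: 2-methylbut-2-ene (18), CC=C(C)C
Why: Olefin cross-metathesis of an allyl arene with excess 2-methylbut-2-ene is the standard allyl-to-prenyl conversion; the cis-disubstituted chromene double bond next to a quaternary carbon and the benzofuran double bond are poor metathesis partners.

Step 9
Reactants: 19 ethyl 6-[(tert-butyldimethylsilyl)oxy]-7-(3-methylbut-2-enyl)-4,5-(2,2-dimethylpyrano)benzofuran-3-carboxylate
Product: 20 [6-[(tert-butyldimethylsilyl)oxy]-7-(3-methylbut-2-enyl)-4,5-(2,2-dimethylpyrano)benzofuran-3-yl]methanol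
Conditions: i-Bu2AlH, CH2Cl2, −78 to 0 °C
Reagents that add atoms: none
Why: Aluminium hydride reduction of the ester to the primary alcohol; alkenes and the aryl silyl ether are inert.

Step 10
Reactants: 20 [6-[(tert-butyldimethylsilyl)oxy]-7-(3-methylbut-2-enyl)-4,5-(2,2-dimethylpyrano)benzofuran-3-yl]methanol
Product: 21 6-[(tert-butyldimethylsilyl)oxy]-7-(3-methylbut-2-enyl)-4,5-(2,2-dimethylpyrano)benzofuran-3-carbaldehyde
Conditions: MnO2, CH2Cl2, rt
Reagents that add atoms: none
Why: MnO2 oxidises the heteroaryl (allylic-type) carbinol selectively to the aldehyde without touching the isolated alkenes; the phenol is silylated, so no phenol oxidation can compete.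

Step 11
Reactants: 5 7-hydroxy-2,2-dimethyl-2H-chromene (1.5 equiv); 21 6-[(tert-butyldimethylsilyl)oxy]-7-(3-methylbut-2-enyl)-4,5-(2,2-dimethylpyrano)benzofuran-3-carbaldehyde
Product: 23 (6aS,11aR)-9-[(tert-butyldimethylsilyl)oxy]-6-hydroxy-10-prenyl bis(2,2-dimethylpyrano)pterocarpan (cis lactol; C6 anomers), via ring-open cis hydroxy aldehyde 22 (not isolated)
Conditions: 9-amino(9-deoxy)epi-quinine (20 mol %), 2-fluorobenzoic acid (40 mol %), toluene, 0 °C to rt
Reagents that add atoms: none
Why: Proposed new method: the primary amine condenses with 21 to a protonated imine that is planar, E-configured and held s-cis by the peri vinyl carbon on C7, which makes C11a a vinylogous oxocarbenium-type β-carbon; the carbon of 5 that is ortho to its hydroxyl and para to the pyran oxygen (future C11b), with the OH hydrogen-bonded to the carboxylate bridging the quinuclidinium and iminium N–H groups, attacks C11a in a Friedel–Crafts conjugate addition that dearomatises the furan ring, and the enamine/imine formed is protonated at C6a and hydrolysed to aldehyde 22. O5 then adds to the C6 carbonyl in a 6-exo-trig hemiacetalisation that closes ring B; only the cis aldehyde can reach, and the labile C6a center equilibrates into it through the enamine or enol. C11a is controlled by the catalyst: in the working model for the (8S,9S) amine the quinoline covers one face of the iminium and the phenol is delivered to the other, the Si face of C11a (O11 > C6a > H), which corresponds to 11aR, with the quinidine-derived pseudo-enantiomer available for the opposite sense; C6a follows from C11a through the cis-only ring closure and C6 forms as an inconsequential anomeric mixture. The closest known reaction types are amine-catalysed iminium Friedel–Crafts/hemiacetalisation of naphthols and other electron-rich phenols with enals to 2-chromanols, cinchona primary-amine iminium activation of α-branched enals, and organocatalytic dearomative conjugate additions to nitrobenzofurans. A primary amine is chosen because the α-aryl substituent and the peri group leave no strain-free planar iminium for a diarylprolinol silyl ether. Site selectivity on 5 rests on sterics (the other ortho carbon lies between two oxygens) and on its blocked para position; chemoselectivity needs C–C bond formation to outrun reversible addition of nitrogen or phenoxide oxygen at C11a and β-elimination of O11 from the enamine, which the acid co-catalyst (fast protonation at C6a) and the lactol trap are meant to secure.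

Step 12
Reactants: 23 (6aS,11aR)-9-[(tert-butyldimethylsilyl)oxy]-6-hydroxy-10-prenyl bis(2,2-dimethylpyrano)pterocarpan (cis lactol)
Product: 24 (2R,3R)-2-aryl-3-(hydroxymethyl)-2,3-dihydrobenzofuran diol (aryl = 7-hydroxy-2,2-dimethyl-2H-chromen-6-yl)
Conditions: NaBH4, CeCl3·7H2O, MeOH/THF, −20 °C
Reagents that add atoms: none
Why: Carbonyl reduction of a masked aldehyde: lactol 23 is the ring tautomer of hydroxy aldehyde 22 (the species passed through in step 11) and reacts through the small open-chain share of this ring–chain equilibrium, which borohydride reduces faster than it can epimerise at low temperature (Luche-type conditions buffer the basicity of the medium); once C6 is an alcohol, C6a is no longer enolisable and its configuration is fixed.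

Step 13
Reactants: 24 (2R,3R)-2-(7-hydroxy-2,2-dimethyl-2H-chromen-6-yl)-3-(hydroxymethyl)-2,3-dihydrobenzofuran diol carrying the ring D substituents of 21
Product: 25 9-O-(tert-butyldimethylsilyl) Lespecyrtin E4, (6aR,11aR)
Conditions: PPh3, DIAD, THF, 0 °C to rt
Reagents that add atoms: none
Why: Intramolecular Mitsunobu etherification; the ring A phenol displaces the activated primary alcohol in a 6-exo-tet closure of ring B, no stereocenter is touched, and the cis arrangement of aryl and CH2OH set in step 11 is what allows closure.

Step 14
Reactants: 25 9-O-(tert-butyldimethylsilyl) Lespecyrtin E4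
Product: 26 Lespecyrtin E4, (6aR,11aR)
Conditions: Bu4NF, AcOH, THF, 0 °C
Reagents that add atoms: none
Why: Fluoride cleaves the aryl silyl ether under buffered, non-acidic conditions that leave the prenyl group, both chromenes and the C11a–O11 bond untouched.

## Compound list

1 | resorcinol | Oc1cccc(O)c1 | starting material
2 | 3-methylbut-2-enoic acid | CC(C)=CC(=O)O | starting material
3 | 7-hydroxy-2,2-dimethylchroman-4-one | CC1(C)CC(=O)c2ccc(O)cc2O1 | intermediate
4 | 2,2-dimethylchromane-4,7-diol (racemic, not isolated) | CC1(C)CC(O)c2ccc(O)cc2O1 | intermediate
5 | 7-hydroxy-2,2-dimethyl-2H-chromene | CC1(C)C=Cc2ccc(O)cc2O1 | intermediate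
6 | 2,4,5-trihydroxybenzaldehyde | O=Cc1cc(O)c(O)cc1O | starting material
7 | allyl bromide | C=CCBr | starting material
8 | 4-(allyloxy)-2,5-dihydroxybenzaldehyde | O=Cc1cc(O)c(OCC=C)cc1O | intermediate
9 | ethyl diazoacetate | CCOC(=O)C=[N+]=[N-] | starting material
10 | ethyl 6-(allyloxy)-2,5-dihydroxy-2,3-dihydrobenzofuran-3-carboxylate (hemiacetal, mixture of stereoisomers, not isolated) | CCOC(=O)C1C(O)Oc2cc(OCC=C)c(O)cc12 | intermediate
11 | ethyl 6-(allyloxy)-5-hydroxybenzofuran-3-carboxylate | CCOC(=O)c1coc2cc(OCC=C)c(O)cc12 | intermediate
12 | 3-chloro-3-methylbut-1-yne | CC(C)(Cl)C#C | starting material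
13 | ethyl 6-(allyloxy)-5-[(2-methylbut-3-yn-2-yl)oxy]benzofuran-3-carboxylate | CCOC(=O)c1coc2cc(OCC=C)c(OC(C)(C)C#C)cc12 | intermediate
14 | ethyl 6-(allyloxy)-4,5-(2,2-dimethylpyrano)benzofuran-3-carboxylate (not isolated) | CCOC(=O)c1coc2cc(OCC=C)c3OC(C)(C)C=Cc3c12 | intermediate
15 | ethyl 7-allyl-6-hydroxy-4,5-(2,2-dimethylpyrano)benzofuran-3-carboxylate | CCOC(=O)c1coc2c(CC=C)c(O)c3OC(C)(C)C=Cc3c12 | intermediate
16 | tert-butyldimethylsilyl chloride | CC(C)(C)[Si](C)(C)Cl | starting material
17 | ethyl 7-allyl-6-[(tert-butyldimethylsilyl)oxy]-4,5-(2,2-dimethylpyrano)benzofuran-3-carboxylate | CCOC(=O)c1coc2c(CC=C)c(O[Si](C)(C)C(C)(C)C)c3OC(C)(C)C=Cc3c12 | intermediate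
18 | 2-methylbut-2-ene | CC=C(C)C | starting material
19 | ethyl 6-[(tert-butyldimethylsilyl)oxy]-7-(3-methylbut-2-enyl)-4,5-(2,2-dimethylpyrano)benzofuran-3-carboxylate | CCOC(=O)c1coc2c(CC=C(C)C)c(O[Si](C)(C)C(C)(C)C)c3OC(C)(C)C=Cc3c12 | intermediate
20 | [6-[(tert-butyldimethylsilyl)oxy]-7-(3-methylbut-2-enyl)-4,5-(2,2-dimethylpyrano)benzofuran-3-yl]methanol | OCc1coc2c(CC=C(C)C)c(O[Si](C)(C)C(C)(C)C)c3OC(C)(C)C=Cc3c12 | intermediate
21 | 6-[(tert-butyldimethylsilyl)oxy]-7-(3-methylbut-2-enyl)-4,5-(2,2-dimethylpyrano)benzofuran-3-carbaldehyde (key-step precursor) | O=Cc1coc2c(CC=C(C)C)c(O[Si](C)(C)C(C)(C)C)c3OC(C)(C)C=Cc3c12 | intermediate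
22 | (2R,3S)-2-(7-hydroxy-2,2-dimethyl-2H-chromen-6-yl)-3-formyl-2,3-dihydrobenzofuran carrying the ring D substituents of 21 (ring-open cis hydroxy aldehyde, not isolated) | CC(C)=CCc1c(O[Si](C)(C)C(C)(C)C)c2c(c3c1O[C@@H](c1cc4c(cc1O)OC(C)(C)C=C4)[C@H]3C=O)C=CC(C)(C)O2 | intermediate
23 | (6aS,11aR)-9-[(tert-butyldimethylsilyl)oxy]-6-hydroxy-10-prenyl pterocarpan carrying 2,2-dimethylpyran rings on C2/C3 and C7/C8 (cis lactol, key-step product; 6R anomer drawn, C6 anomeric mixture) | CC(C)=CCc1c(O[Si](C)(C)C(C)(C)C)c2c(c3c1O[C@H]1c4cc5c(cc4O[C@@H](O)[C@@H]31)OC(C)(C)C=C5)C=CC(C)(C)O2 | intermediate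
24 | (2R,3R)-2-(7-hydroxy-2,2-dimethyl-2H-chromen-6-yl)-3-(hydroxymethyl)-2,3-dihydrobenzofuran carrying the ring D substituents of 21 (diol) | CC(C)=CCc1c(O[Si](C)(C)C(C)(C)C)c2c(c3c1O[C@@H](c1cc4c(cc1O)OC(C)(C)C=C4)[C@H]3CO)C=CC(C)(C)O2 | intermediate
25 | 9-O-(tert-butyldimethylsilyl) Lespecyrtin E4, (6aR,11aR) | CC(C)=CCc1c(O[Si](C)(C)C(C)(C)C)c2c(c3c1O[C@H]1c4cc5c(cc4OC[C@@H]31)OC(C)(C)C=C5)C=CC(C)(C)O2 | intermediate
26 | Lespecyrtin E4, (6aR,11aR) | CC(C)=CCc1c(O)c2c(c3c1O[C@H]1c4cc5c(cc4OC[C@@H]31)OC(C)(C)C=C5)C=CC(C)(C)O2 | target

## Step count and least certain steps

Total step count: 14. Longest linear sequence: 12 steps (steps 3 to 14, from 6); the ring A branch (steps 1 and 2) joins at step 11.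

**Step 11 (key step).**
- What may go wrong: no productive turnover. The iminium ion of a vinylogous ester that must also give up the furan aromaticity is a weak electrophile. Reversible addition of the catalyst nitrogen or of phenoxide oxygen at C11a, and β-elimination of O11 from the enamine (ring-opening to a 2,3-diarylacrolein), can drain material. If the addition does proceed, facial selectivity may be poor or of the opposite sense, because the stereocontrolling groups of the catalyst sit far from C11a.
- Fallback (known chemistry; sets out from 5 and returns at 26): ortho-formylation of 5 (MgCl2, Et3N, paraformaldehyde, MeCN, reflux) at the less hindered ortho carbon gives 7-hydroxy-2,2-dimethyl-2H-chromene-6-carbaldehyde F1. Annulation with vinyltriphenylphosphonium bromide and K2CO3 (oxa-Michael addition, then intramolecular Wittig reaction) turns F1 into the bis-chromene 8,8-dimethyl-2H,8H-pyrano[3,2-g]chromene F2, whose unsubstituted pyran ring holds C6, C6a and C11a. Commercial 2-(allyloxy)phenol is oxidised with (KSO3)2NO to 2-(allyloxy)-1,4-benzoquinone F3. A titanium TADDOLate (from TiCl4, Ti(Oi-Pr)4 and the TADDOL antipode that leads to the 6aR,11aR series; CH2Cl2, −78 °C) promotes the asymmetric [3+2] union of F2 and F3, forming C6a–C6b and then O11–C11a with cis fusion, to the (6aR,11aR)-9-(allyloxy)-8-hydroxy pterocarpan F4. This step needs the unsubstituted chromene double bond to react in preference to the one flanked by the gem-dimethyl carbon. O8 is alkylated with 12 (K2CO3, KI, CuI, acetone) to the 8-O-(1,1-dimethylpropargyl) ether F5. Heating as in step 6 takes F5 through the 9-O-allyl bis-pyrano pterocarpan F6 (not isolated) to the 10-allyl-9-hydroxy bis-pyrano pterocarpan F7, and cross-metathesis of F7 with 18 as in step 8 gives 26.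

**Step 4.**
- What may go wrong: O-alkylation of the free 5-hydroxyl by the protonated diazoacetate, and slow addition to an aldehyde that is deactivated by its para alkoxy group, so that diazoacetate decomposition wins; oxidation of the hydroquinone unit is a further loss.
- Fallback (sets out from 8 and returns at 11): the non-chelated 5-hydroxyl of 8 is acylated (pivaloyl chloride, pyridine, CH2Cl2, 0 °C) to 4-(allyloxy)-2-hydroxy-5-(pivaloyloxy)benzaldehyde F8. The homologation with 9 is run as in step 4 on this mono-phenol, the substrate class for which it is established, through the hemiacetal ethyl 6-(allyloxy)-2-hydroxy-5-(pivaloyloxy)-2,3-dihydrobenzofuran-3-carboxylate F9 (not isolated) to ethyl 6-(allyloxy)-5-(pivaloyloxy)benzofuran-3-carboxylate F10. K2CO3 in ethanol removes the pivalate to give 11.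

**Step 3.**
- What may go wrong: alkylation at a second oxygen or at O5 instead of O4, and air oxidation of the 2,5-dihydroxy unit under base.
- Fallback (sets out from 7 and returns at 8): commercial 2,4-dihydroxybenzaldehyde, for which mono-alkylation of the 4-hydroxyl is routine, is allylated with 7 (K2CO3, acetone) to 4-(allyloxy)-2-hydroxybenzaldehyde F11. The missing oxygen is then introduced para to the free hydroxyl by Elbs persulfate oxidation (K2S2O8, aqueous NaOH) through potassium 2-(allyloxy)-5-formyl-4-hydroxyphenyl sulfate F12 (not isolated), whose acid hydrolysis gives 8.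

**Step 6.**
- What may go wrong: thermal degradation when both shifts are forced in one pot, or failure of the propargyl shift onto the hindered carbon peri to the ester, so that elimination of the tertiary ether competes.
- Fallback (sets out from 11 and returns at 15): the pyran is built by condensation instead of rearrangement. 11 is heated with 3-methylbut-2-enal and PhB(OH)2 (AcOH, toluene, reflux, water removal). The 2-phenyl-4H-1,3,2-benzodioxaborinine F13 (not isolated) loses phenylboronic acid to an ortho-quinone methide that closes by oxa-6π to 14, now isolated. The allyl Claisen shift of 14 to 15 is then run as a separate operation.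

**Step 12.**
- What may go wrong: base-mediated epimerisation at C6a, or β-elimination of O11, in the ring-open aldehyde before hydride arrives; partial loss of the aryl silyl ether in methanol is a lesser concern.
- Fallback (sets out from 23 and returns at 25): direct ionic deoxygenation of the lactol with Et3SiH and BF3·OEt2 (CH2Cl2, −78 °C). Hydride is delivered to the cyclic oxocarbenium ion, so C6a is never enolisable and ring B stays closed. It is not the first choice because the Lewis acid can also ionise the C11a–O11 bond; it makes no new compound.

## Further compounds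

F1 | step 11 | 7-hydroxy-2,2-dimethyl-2H-chromene-6-carbaldehyde | CC1(C)C=Cc2cc(C=O)c(O)cc2O1
F2 | step 11 | 8,8-dimethyl-2H,8H-pyrano[3,2-g]chromene | CC1(C)C=Cc2cc3C=CCOc3cc2O1
F3 | step 11 | 2-(allyloxy)-1,4-benzoquinone | C=CCOC1=CC(=O)C=CC1=O
F4 | step 11 | (6aR,11aR)-9-(allyloxy)-8-hydroxy pterocarpan with a 2,2-dimethylpyran ring on C2/C3 | c1c(OCC=C)c(O)cc3c1O[C@H]1c4cc5c(cc4OC[C@@H]31)OC(C)(C)C=C5
F5 | step 11 | (6aR,11aR)-9-(allyloxy)-8-[(2-methylbut-3-yn-2-yl)oxy] pterocarpan with a 2,2-dimethylpyran ring on C2/C3 | c1c(OCC=C)c(OC(C)(C)C#C)cc3c1O[C@H]1c4cc5c(cc4OC[C@@H]31)OC(C)(C)C=C5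
F6 | step 11 | (6aR,11aR)-9-(allyloxy) pterocarpan with 2,2-dimethylpyran rings on C2/C3 and C7/C8 (not isolated) | c1c(OCC=C)c2c(c3c1O[C@H]1c4cc5c(cc4OC[C@@H]31)OC(C)(C)C=C5)C=CC(C)(C)O2
F7 | step 11 | (6aR,11aR)-10-allyl-9-hydroxy pterocarpan with 2,2-dimethylpyran rings on C2/C3 and C7/C8 | C=CCc1c(O)c2c(c3c1O[C@H]1c4cc5c(cc4OC[C@@H]31)OC(C)(C)C=C5)C=CC(C)(C)O2
F8 | step 4 | 4-(allyloxy)-2-hydroxy-5-(pivaloyloxy)benzaldehyde | O=Cc1cc(OC(=O)C(C)(C)C)c(OCC=C)cc1O
F9 | step 4 | ethyl 6-(allyloxy)-2-hydroxy-5-(pivaloyloxy)-2,3-dihydrobenzofuran-3-carboxylate (hemiacetal, mixture of stereoisomers, not isolated) | CCOC(=O)C1C(O)Oc2cc(OCC=C)c(OC(=O)C(C)(C)C)cc12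
F10 | step 4 | ethyl 6-(allyloxy)-5-(pivaloyloxy)benzofuran-3-carboxylate | CCOC(=O)c1coc2cc(OCC=C)c(OC(=O)C(C)(C)C)cc12
F11 | step 3 | 4-(allyloxy)-2-hydroxybenzaldehyde | O=Cc1ccc(OCC=C)cc1O
F12 | step 3 | potassium 2-(allyloxy)-5-formyl-4-hydroxyphenyl sulfate (not isolated) | O=Cc1cc(OS(=O)(=O)[O-])c(OCC=C)cc1O.[K+]
F13 | step 6 | 2-phenyl-4-(2-methylprop-1-enyl)-4H-1,3,2-dioxaborinine fused at C4/C5 of ethyl 6-(allyloxy)benzofuran-3-carboxylate (not isolated) | CCOC(=O)c1coc2cc(OCC=C)c3OB(c4ccccc4)OC(C=C(C)C)c3c12
F0 | step 12 | none | none
A1 | alternative 1 | cis-chromane with a diazo enone on C6a and a (5-methylhex-4-en-1-ynyl) ether on C11a | CC(C)=CCC#CO[C@H]1c2cc3C=CC(C)(C)Oc3cc2OC[C@H]1C(=[N+]=[N-])C(=O)/C=C/OC(C)(C)C#C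
A2 | alternative 1 | 9-hydroxy-10-prenyl pterocarpan 8-(1,1-dimethylpropargyl) ether | CC(C)=CCc1c(O)c(OC(C)(C)C#C)cc3c1O[C@H]1c4cc5c(cc4OC[C@@H]31)OC(C)(C)C=C5
A3 | alternative 2 | methyl 2-diazo-2-aryl acetate with the ortho O-CH2-aryl ether (ring D aryldiazoacetate) | COC(=O)C(=[N+]=[N-])c1cc(O[Si](C)(C)C(C)(C)C)c(OCOC)c(CC=C(C)C)c1OCc1cc2C=CC(C)(C)Oc2cc1O[Si](C)(C)C(C)(C)C
A4 | alternative 2 | cis-2-aryl-2,3-dihydrobenzofuran-3-carboxylate | CC(C)=CCc1c(OCOC)c(O[Si](C)(C)C(C)(C)C)cc2c1O[C@@H](c1cc3C=CC(C)(C)Oc3cc1O[Si](C)(C)C(C)(C)C)[C@H]2C(=O)OC
A5 | alternative 3 | (6aR,11aR)-3,8-dihydroxy-9-methoxy-10-prenyl pterocarpan-2,7-dicarbaldehyde | CC(C)=CCc1c(OC)c(O)c(C=O)c2c1O[C@H]1c3cc(C=O)c(O)cc3OC[C@@H]21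
A6 | alternative 3 | 2-methylprop-1-enylmagnesium bromide | CC(C)=C[Mg]Br
A7 | alternative 3 | 9-O-methyl Lespecyrtin E4 | CC(C)=CCc1c(OC)c2c(c3c1O[C@H]1c4cc5c(cc4OC[C@@H]31)OC(C)(C)C=C5)C=CC(C)(C)O2
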